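The easy step came first: I divided each target reading by the substrate reading beside it.

| flask | substrate | temperature | remark | time |
|---|---|---|---|---|
| north | 0.048 M | 96 °C | run made earlier |  |
| north-east | 0.11 M | 110 °C | run made earlier |  |
| oak | 0.072 M |  | at 115 °C until 20 min, from then on at 90 °C | 1.0 h |
| ash | 0.072 M | 90 °C |  | 1.0 h |
| birch | 0.072 M | 115 °C |  | 1.0 h |

| run | time / min | target / % | substrate / % |
|---|---|---|---|
| north | 5.00 | 27 | 29 |
| north | 8.00 | 24 | 28 |
| north | 12.0 | 23 | 25 |
| north | 15.0 | 21 | 28 |
| north | 25.0 | 19 | 23 |
| north | 40.0 | 18 | 22 |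
| north | 60.0 | 16 | 19 |
| north-east | 3.00 | 24 | 38 |
| north-east | 6.00 | 19 | 34 |
| north-east | 10.0 | 13 | 27 |
| north-east | 12.0 | 16 | 26 |
| north-east | 15.0 | 15 | 21 |
| north-east | 20.0 | 11 | 21 |

(scatter of a reading: 1.5 percentage points)



- which flask leads in amount of target, in percent of the substrate charged ("all alike" within 1.5 percentage points) (oak / ash / birch / all alike)
- how much target is there at the end, in percent of the substrate charged: oak
- how much target is there at the end, in percent of the substrate charged: ash
- how much target is there at the end, in percent of the substrate charged: birch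

I followed one molecule of the pair, substrate and target. Over the north run, [target]/[substrate] read 0.851, and over the north-east run 0.587. Taking the logarithm as straight in temperature gave 0.997 at 90 °C and 0.514 at 115 °C. I called this the odds of the pair at the temperature of the moment, so a molecule still in the pair was target with a chance of 49.9% at 90 °C and 33.9% at 115 °C.

But the ratio might have been passing, not balanced. In the north run it went from 0.931 to 0.842 while the pair fell from 56.0% to 35.0%, so I took it for a fast balance, a pre-equilibrium.

Yet odds don't tell how many molecules stay in the pair. The other fork is leaving it, which the falling sums put at 0.00855 min⁻¹ in the north run and 0.0389 min⁻¹ in the north-east run. Stretched the same way, that gave 0.00446 min⁻¹ and 0.0669 min⁻¹. Starting from 56.0%, I reckoned target at 21.4% for ash, 6.14% for oak and 0.344% for birch, with ash highest. But 115 °C lies beyond the hottest run, so I trusted the order more than the birch amount.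

The forecast chose ash, with 10% for oak, 21% for ash and 4% for birch, holding that “the equilibrium favours target more when cooler”. Its birch stood above mine.

The flasks gave 8.95% for oak, 16.8% for ash and 6.38% for birch, so ash led.

    substrate ⇌ target (K = 1.00, k = 1.10 min⁻¹, Ea = 92.0 kJ mol⁻¹, ΔH = −32.0 kJ mol⁻¹)
    target ⇌ isomer of the product A (K = 2.00, k = 0.400 min⁻¹, Ea = 109 kJ mol⁻¹, ΔH = −52.0 kJ mol⁻¹)
    isomer of the product A ⇌ isomer of the product B (K = 1.50, k = 0.0120 min⁻¹, Ea = 107 kJ mol⁻¹, ΔH = −12.0 kJ mol⁻¹)
    2 substrate → self-condensation product (k = 0.250 M⁻¹ min⁻¹, Ea = 81.0 kJ mol⁻¹)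
    (constants at 90 °C)

Up to the change at 20 min, oak had 48.2% as self-condensation product, and its [target]/[substrate] stood at 0.507, near the hot odds of 0.514. After cooling, oak's isomer of the product A rose from 7.67% at the change to 19.6% at 0.500 h, while oak's substrate plus target fell from 34.4% at the change to 17.9% at 1.00 h, when its ratio stood at 1.00, near the cool odds of 0.997. In the neighbour of oak charged with 0.018 M, the odds turn 14.5% of substrate into 14.5% of target; the computed result is 14.5%.

The earlier runs and the new flask come from a simulation with made-up constants.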